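Remark on the chemistry: the target has no stereocentre. The o-silylaryl triflate 1 and 2-bromo-1,3-oxazole 6 are taken as catalogue compounds. The carbinol 18 forms as a racemate and its only stereocentre is destroyed in the same step.

## Analysis of the target

The target is a linear array of three azoles. A 1H-indole is joined through C3 to C5 of a 1,3-oxazole, whose C2 carries a pyrrol-2-yl group and whose C4 carries iodine. The benzo ring of the indole is 1,2,3,5-tetrasubstituted: C7a (N1), C3a (C3), C4 (OMe) and C6 (Br). Nitrogen, methoxy and bromine are therefore mutually meta, and any classical closure onto such an aniline ring has two non-equivalent ortho carbons to choose from. Sensitive groups are the oxazole C4–I bond (cleaved by zerovalent palladium, by halogen–metal exchange and by reducing agents), the aryl C6–Br bond, and two electron-rich N–H azoles, of which the pyrrole is highly prone to electrophilic halogenation and to acid. The main difficulty is that iodine sits on the least nucleophilic and least acidic ring carbon, while the pyrrole and indole are the most nucleophilic sites, so a late electrophilic iodination cannot be selective. Two different carbon–halogen bonds must also survive every bond-forming step.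

The feature that invites the key step is the contiguous triad C7a(N1)–C3a(C3)–C4(OMe) of the benzo ring. An aryne spanning C3a≡C7a has the methoxy group on the neighbouring carbon C4, and that substituent alone decides that nitrogen adds at C7a and carbon at C3a. A second feature is used before it: in the oxazole, C5 lies next to O1, so a carbanion at C5 with iodine at C4 is the thermodynamic end point of a halogen dance.

## Retrosynthetic reasoning

**20 from 19.** The last disconnection only removes the sulfonyl group from N1 of the indole and the alkoxymethyl group from the pyrrole nitrogen. Both N–H bonds are kept masked until the end, because the organolithium steps and the aryne step each need them blocked. One fluoride treatment should cleave both.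

**19 from 3 and 16 (through 17 and 18).** The bonds N1–C7a and C3–C3a of the indole are cut together. This separates the halogenated benzene ring from everything else. It also turns the regiochemical problem of the tetrasubstituted benzo ring into the polarisation of aryne 17 by its methoxy neighbour. The forward reaction has three tasks. The sulfonamide nitrogen of 16 must add to the aryne carbon remote from methoxy. The aryl anion next to methoxy must close onto the ketone of 16 to give 18. Dehydration must then aromatise the new five-membered ring. This builds the indole and attaches the complete iodo-oxazolyl-pyrrole unit in one operation, with no palladium near C–I or C–Br.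

**16 from 11 and 13 (through 14 and 15).** The oxazole C5–C(=O) bond is cut. The forward step must move iodine from C5 to C4 and leave the carbanion at C5, which a lithium amide induces as a halogen dance giving 14. Acylation of 14 by the metalated amide 15 then gives the ketone. The iodine thus reaches C4 without any electrophilic iodination in the presence of a pyrrole.

**11 from 9 (through 10).** The C5–I bond is traced to the most acidic C–H of 9, removed by a lithium amide and replaced by iodine.

**9 from 5 and 6 (through 7 and 8); 5 from 4.** The pyrrole C2–oxazole C2 bond is cut as a Negishi coupling. The alkoxymethyl group on nitrogen directs lithiation of 5 to C2. It does not acidify the remaining pyrrole α-position towards lithium amides, and it should survive fluoride at room temperature.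

**13 from 12.** Amide formation gives the acylating agent that carries the N–CH2–C(=O) unit, which becomes N1, C2 and C3 of the indole.

**3 from 2 from 1.** The C–Br bond (C6 of the indole) is traced to the only C–H of 1 that has no ortho substituent. Iridium-catalysed borylation selects it on steric grounds, and copper-mediated bromodeboronation converts boron into bromine.

## Alternatives that were turned down

**Alternative 1:** the textbook route cuts the indole C3–oxazole C5 bond and the oxazole C2–pyrrole C2 bond, both as palladium-catalysed cross-couplings. The 3-iodoindole A1, made from the purchasable parent indole by N-sulfonylation and C3 iodination, would undergo Suzuki coupling with the 2-silyl oxazol-5-yl boronate A2 to give A3. The oxazole C4 would then be lithiated and iodinated, the silyl placeholder exchanged for a halogen, and the pyrrole attached by a second coupling. It was turned down for these reasons: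
- Every catalytic step must distinguish C3–I from C6–Br, and later a C2–halogen from C4–I on the same oxazole.
- The C4 iodination needs a strong base next to an aryl bromide.
- The placeholder at C2 costs two extra operations.
- The route forms no ring and sets no substitution pattern: all three rings are bought and then joined one bond at a time.

**Alternative 2:** the oxazole O1–C2 and C4–C5 unsaturation are made by Robinson–Gabriel cyclodehydration of the keto amide A4. This follows the presumed biogenesis from a tryptophan–proline dipeptide and would give the iodine-free oxazole A5, to be iodinated at C4 last. It was turned down for these reasons: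
- In A5 an electrophilic iodine source would attack the pyrrole α- and β-carbons and indole C2 well before oxazole C4.
- A metalation route would again need both N–H groups protected and a strong base beside C6–Br.
- A4 already presupposes the regiodefined 6-bromo-4-methoxyindole, so the benzo-ring problem is not addressed.

**Alternative 3:** the same two indole bonds as in the chosen route are made one after the other in a Bischler-type sequence. The N-aryl amino ketone A6 would be formed by N-alkylation of the 3-bromo-5-methoxy-substituted aniline nitrogen, then closed by acid-mediated electrophilic attack of the ketone on the aniline ring. It was turned down for these reasons: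
- The ring offers two ortho carbons. The one needed lies between nitrogen and methoxy. The other lies between nitrogen and bromine and is para to methoxy.
- Electrophilic closure should prefer the para-to-methoxy carbon, leading mainly to the wrong isomer A7 (4-bromo-6-methoxy).
- The strong acid required would also endanger the pyrrole protecting group and the C–I bond.

Key step: step 8

## Route

Step 1
Reactants: 1 3-methoxy-2-(trimethylsilyl)phenyl trifluoromethanesulfonate
Product: 2 3-methoxy-5-(4,4,5,5-tetramethyl-1,3,2-dioxaborolan-2-yl)-2-(trimethylsilyl)phenyl trifluoromethanesulfonate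
Conditions: [Ir(OMe)(cod)]2 (1.5 mol%), 4,4'-di-tert-butyl-2,2'-bipyridine (3 mol%), B2pin2 (1.0 equiv), cyclohexane, 80 °C
Reagents that add atoms: bis(pinacolato)diboron, CC1(C)OB(OC1(C)C)B1OC(C)(C)C(C)(C)O1
Why: Sterically controlled iridium-catalysed aromatic C–H borylation; of the three ring C–H bonds only C5–H has no ortho substituent, so boron should enter meta to both oxygen substituents. Aryl triflates and aryl silanes are tolerated by this catalyst system.

Step 2
Reactants: 2 3-methoxy-5-(4,4,5,5-tetramethyl-1,3,2-dioxaborolan-2-yl)-2-(trimethylsilyl)phenyl trifluoromethanesulfonate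
Product: 3 5-bromo-3-methoxy-2-(trimethylsilyl)phenyl trifluoromethanesulfonate
Conditions: CuBr2 (3 equiv), MeOH/H2O (1:1), 80 °C
Reagents that add atoms: copper dibromide, Br[Cu]Br
Why: Copper-mediated ipso-bromodeboronation of an aryl pinacol boronate; the C–B bond is replaced by C–Br at the same carbon, so the regiochemistry fixed in step 1 is carried over. The triflate-bearing ring is electron-poor, which should disfavour electrophilic attack at the silyl-bearing carbon.

Step 3
Reactants: 4 1H-pyrrole
Product: 5 1-{[2-(trimethylsilyl)ethoxy]methyl}-1H-pyrrole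
Conditions: NaH (1.1 equiv), DMF, 0 °C; SEMCl (1.05 equiv), 0 °C to rt
Reagents that add atoms: 2-(trimethylsilyl)ethoxymethyl chloride, C[Si](C)(C)CCOCCl
Why: N-alkylation of the sodium pyrrolide with an alkoxymethyl chloride; the hard counter-ion and DMF favour N- over C-alkylation.

Step 4
Reactants: 5 1-{[2-(trimethylsilyl)ethoxy]methyl}-1H-pyrrole; 6 2-bromo-1,3-oxazole
Product: 9 2-(1-{[2-(trimethylsilyl)ethoxy]methyl}-1H-pyrrol-2-yl)-1,3-oxazole, via 2-lithiopyrrole 7 (not isolated), via pyrrolylzinc chloride 8 (not isolated)
Conditions: n-BuLi (1.05 equiv), DME, −5 °C; ZnCl2 (1.1 equiv), THF, 0 °C to rt; then 6 (0.9 equiv), Pd(PPh3)4 (3 mol%), THF, 60 °C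
Reagents that add atoms: none
Why: Directed α-lithiation of the N-alkoxymethyl pyrrole, transmetalation to zinc and Negishi coupling with the 2-halo-oxazole, whose C2–Br bond is the most reactive position of an oxazole towards oxidative addition.

Step 5
Reactants: 9 2-(1-{[2-(trimethylsilyl)ethoxy]methyl}-1H-pyrrol-2-yl)-1,3-oxazole
Product: 11 5-iodo-2-(1-{[2-(trimethylsilyl)ethoxy]methyl}-1H-pyrrol-2-yl)-1,3-oxazole, via 5-lithiooxazole 10 (not isolated)
Conditions: LDA (1.0 equiv), THF, −78 °C; cannulated into ICH2CH2I (1.2 equiv), THF, −78 °C to rt
Reagents that add atoms: 1,2-diiodoethane, ICCI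
Why: Deprotonation of a 2-substituted oxazole by a lithium amide occurs at C5, the most acidic remaining C–H, and the N-alkoxymethyl pyrrole is not lithiated by LDA at −78 °C. Diiodoethane iodinates the carbanion without attacking the electron-rich pyrrole, and inverse addition keeps base away from the product so that no premature halogen migration occurs.

Step 6
Reactants: 12 N-(4-methylbenzenesulfonyl)glycine
Product: 13 N-methoxy-N-methyl-2-(4-methylbenzenesulfonamido)acetamide
Conditions: MeNHOMe·HCl (1.2 equiv), EDC·HCl (1.2 equiv), HOBt (cat.), N-methylmorpholine (2.5 equiv), CH2Cl2, 0 °C to rt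
Reagents that add atoms: N,O-dimethylhydroxylamine hydrochloride, CNOC.Cl
Why: Standard carbodiimide amidation to the N-methoxy-N-methylamide; the sulfonamide N–H is not nucleophilic enough to compete.

Step 7
Reactants: 11 5-iodo-2-(1-{[2-(trimethylsilyl)ethoxy]methyl}-1H-pyrrol-2-yl)-1,3-oxazole; 13 N-methoxy-N-methyl-2-(4-methylbenzenesulfonamido)acetamide
Product: 16 N-{2-[4-iodo-2-(1-{[2-(trimethylsilyl)ethoxy]methyl}-1H-pyrrol-2-yl)-1,3-oxazol-5-yl]-2-oxoethyl}-4-methylbenzenesulfonamide, via 4-iodo-5-lithiooxazole 14 (not isolated), via chloromagnesium sulfonamide 15 (not isolated)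
Conditions: LDA (1.3 equiv), THF, −78 °C, 45 min; then 13 pre-treated with i-PrMgCl (1.0 equiv, THF, −20 °C), −78 to 0 °C; aq. NH4Cl
Reagents that add atoms: none
Why: Base-induced halogen dance of a 5-halo-oxazole: deprotonation at C4 and intermolecular iodine–lithium exchange should converge on the 4-iodo-5-lithio isomer, whose carbanion is stabilised next to O1. Weinreb ketone synthesis with the N-metalated amide then stops at the ketone, because the chelated tetrahedral intermediate survives until work-up.

Step 8
Reactants: 3 5-bromo-3-methoxy-2-(trimethylsilyl)phenyl trifluoromethanesulfonate; 16 N-{2-[4-iodo-2-(1-{[2-(trimethylsilyl)ethoxy]methyl}-1H-pyrrol-2-yl)-1,3-oxazol-5-yl]-2-oxoethyl}-4-methylbenzenesulfonamide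
Product: 19 6-bromo-3-[4-iodo-2-(1-{[2-(trimethylsilyl)ethoxy]methyl}-1H-pyrrol-2-yl)-1,3-oxazol-5-yl]-4-methoxy-1-(4-methylbenzenesulfonyl)-1H-indole, via aryne 17 (not isolated), via indolin-3-ol 18 (not isolated)
Conditions: 3 (1.3 equiv), CsF (3 equiv), MeCN, 25 °C; aqueous work-up, then crude in CH2Cl2 with camphorsulfonic acid (20 mol%), 25 °C
Reagents that add atoms: none
Why: Fluoride removes the silyl group of 3 and triflate leaves to give aryne 17; the sulfonamide anion of 16 adds to the aryne, the resulting aryl anion attacks the ketone to give carbinol 18, and acid-catalysed loss of water aromatises the new ring to 19. The closest known reaction type is the aryne annulation of α-amino ketones to indoles (the aryne variant of the Bischler–Möhlau synthesis), together with the fluoride-mediated N-arylation of sulfonamides by o-silylaryl triflates. The one ring closed is the five-membered ring of the indole, formed by 5-exo-trig attack of the aryl anion on the carbonyl carbon after the intermolecular N–C bond formation. Regioselectivity is the selectivity the step needs: the methoxy group on the carbon flanking the triple bond polarises the aryne so that the nucleophile attacks the distal carbon and the negative charge develops on the carbon next to the inductively withdrawing oxygen. This places nitrogen at C7a and the ketone carbon at C3a, hence methoxy at C4 and bromine at C6; the bromine is meta to the attacked carbon and should exert only a weak opposing bias. No stereocentre survives, since the carbinol carbon of 18 is formed racemic and becomes sp2 on dehydration. Chemoselectivity rests on the sulfonamide being the only acidic N–H (the pyrrole nitrogen is blocked and its protecting group should resist CsF at 25 °C), and the tertiary alkoxide is reprotonated by unreacted sulfonamide, which propagates the reaction. Ionisation of the carbinol is assisted by the ortho-methoxy aryl and oxazolyl groups and driven by aromatisation.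

Step 9
Reactants: 19 6-bromo-3-[4-iodo-2-(1-{[2-(trimethylsilyl)ethoxy]methyl}-1H-pyrrol-2-yl)-1,3-oxazol-5-yl]-4-methoxy-1-(4-methylbenzenesulfonyl)-1H-indole
Product: 20 6-bromo-3-[4-iodo-2-(1H-pyrrol-2-yl)-1,3-oxazol-5-yl]-4-methoxy-1H-indole
Conditions: TBAF (1 M in THF, 8 equiv), ethylenediamine (3 equiv), THF, 65 °C; aq. NH4Cl
Reagents that add atoms: none
Why: Fluoride attacks the sulfonyl sulfur of N-sulfonyl indoles and the silicon of the alkoxymethyl group, which fragments to ethylene, formaldehyde and the pyrrolide; ethylenediamine traps the formaldehyde. Aryl bromide and the oxazole C4–I bond, the least electrophilic position of the oxazole, should not react with fluoride.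

## Compound list

1 | 3-methoxy-2-(trimethylsilyl)phenyl trifluoromethanesulfonate | COc1cccc(OS(=O)(=O)C(F)(F)F)c1[Si](C)(C)C | starting material
2 | 3-methoxy-5-(4,4,5,5-tetramethyl-1,3,2-dioxaborolan-2-yl)-2-(trimethylsilyl)phenyl trifluoromethanesulfonate | COc1cc(B2OC(C)(C)C(C)(C)O2)cc(OS(=O)(=O)C(F)(F)F)c1[Si](C)(C)C | intermediate
3 | 5-bromo-3-methoxy-2-(trimethylsilyl)phenyl trifluoromethanesulfonate | COc1cc(Br)cc(OS(=O)(=O)C(F)(F)F)c1[Si](C)(C)C | intermediate
4 | 1H-pyrrole | c1cc[nH]c1 | starting material
5 | 1-{[2-(trimethylsilyl)ethoxy]methyl}-1H-pyrrole | C[Si](C)(C)CCOCn1cccc1 | intermediate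
6 | 2-bromo-1,3-oxazole | Brc1ncco1 | starting material
7 | 2-lithio-1-{[2-(trimethylsilyl)ethoxy]methyl}-1H-pyrrole | [Li]c1cccn1COCC[Si](C)(C)C | intermediate (not isolated)
8 | chloro(1-{[2-(trimethylsilyl)ethoxy]methyl}-1H-pyrrol-2-yl)zinc | Cl[Zn]c1cccn1COCC[Si](C)(C)C | intermediate (not isolated)
9 | 2-(1-{[2-(trimethylsilyl)ethoxy]methyl}-1H-pyrrol-2-yl)-1,3-oxazole | C[Si](C)(C)CCOCn1cccc1-c1ncco1 | intermediate
10 | 5-lithio-2-(1-{[2-(trimethylsilyl)ethoxy]methyl}-1H-pyrrol-2-yl)-1,3-oxazole | [Li]c1cnc(o1)-c1cccn1COCC[Si](C)(C)C | intermediate (not isolated)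
11 | 5-iodo-2-(1-{[2-(trimethylsilyl)ethoxy]methyl}-1H-pyrrol-2-yl)-1,3-oxazole | Ic1cnc(o1)-c1cccn1COCC[Si](C)(C)C | intermediate
12 | N-(4-methylbenzenesulfonyl)glycine | Cc1ccc(cc1)S(=O)(=O)NCC(=O)O | starting material
13 | N-methoxy-N-methyl-2-(4-methylbenzenesulfonamido)acetamide | Cc1ccc(cc1)S(=O)(=O)NCC(=O)N(C)OC | intermediate
14 | 4-iodo-5-lithio-2-(1-{[2-(trimethylsilyl)ethoxy]methyl}-1H-pyrrol-2-yl)-1,3-oxazole | [Li]c1oc(nc1I)-c1cccn1COCC[Si](C)(C)C | intermediate (not isolated)
15 | N-chloromagnesio derivative of 13 | Cc1ccc(cc1)S(=O)(=O)N([Mg]Cl)CC(=O)N(C)OC | intermediate (not isolated)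
16 | N-{2-[4-iodo-2-(1-{[2-(trimethylsilyl)ethoxy]methyl}-1H-pyrrol-2-yl)-1,3-oxazol-5-yl]-2-oxoethyl}-4-methylbenzenesulfonamide | Cc1ccc(cc1)S(=O)(=O)NCC(=O)c1oc(nc1I)-c1cccn1COCC[Si](C)(C)C | intermediate
17 | 5-bromo-3-methoxybenzyne (5-bromo-1,2-didehydro-3-methoxybenzene) | COC1=CC(Br)=CC#C1 | intermediate (not isolated)
18 | 6-bromo-3-[4-iodo-2-(1-{[2-(trimethylsilyl)ethoxy]methyl}-1H-pyrrol-2-yl)-1,3-oxazol-5-yl]-4-methoxy-1-(4-methylbenzenesulfonyl)-2,3-dihydro-1H-indol-3-ol (racemic) | COc1cc(Br)cc2c1C(O)(c1oc(nc1I)-c1cccn1COCC[Si](C)(C)C)CN2S(=O)(=O)c1ccc(C)cc1 | intermediate (not isolated)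
19 | 6-bromo-3-[4-iodo-2-(1-{[2-(trimethylsilyl)ethoxy]methyl}-1H-pyrrol-2-yl)-1,3-oxazol-5-yl]-4-methoxy-1-(4-methylbenzenesulfonyl)-1H-indole | COc1cc(Br)cc2c1c(cn2S(=O)(=O)c1ccc(C)cc1)-c1oc(nc1I)-c1cccn1COCC[Si](C)(C)C | intermediate
20 | 6-bromo-3-[4-iodo-2-(1H-pyrrol-2-yl)-1,3-oxazol-5-yl]-4-methoxy-1H-indole | COc1cc(Br)cc2[nH]cc(-c3oc(-c4ccc[nH]4)nc3I)c12 | target

## Step count and uncertain steps

Total step count: 9. Longest linear sequence: 6 steps (steps 3, 4, 5, 7, 8, 9 from pyrrole 4). Steps 1–2 and step 6 are side branches that join in steps 8 and 7.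

**Step 8 (key step).** Three processes could go wrong. The aryl anion may be protonated before it closes onto the ketone, which would stop at plain N-arylation. The aryne may undergo [4+2] cycloaddition with the pyrrole or oxazole of 16 or 19 when the sulfonamide anion is in low concentration. The remote bromine may erode the regioselectivity of addition.
Fallback: the annulation would be run on a simpler partner and the oxazole attached afterwards by carbonyl addition. It sets out from 12 and 3. Esterification of 12 (MeOH, cat. H2SO4) would give methyl N-(4-methylbenzenesulfonyl)glycinate F1. F1 and 3 with CsF in MeCN should give, by the same N-addition and then acyl substitution at the ester, 6-bromo-4-methoxy-1-(4-methylbenzenesulfonyl)indolin-3-one F2, with the same methoxy-controlled regiochemistry. Addition of 14 (generated from 11 as in step 7) to the ketone of F2, with anhydrous CeCl3 as additive to suppress enolisation, should give 18. Acid-catalysed dehydration as in step 8 brings the route back at 19.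

**Step 7.** The iodine migration may be incomplete and may disproportionate into de-iodinated and di-iodinated oxazoles. The addition of the stabilised heteroaryllithium to the N-metalated amide may be slow, so that proton transfer competes.
Fallback: the nitrogen would be introduced after the C–C bond. It sets out from 11. Carbanion 14, generated as before, would be acylated with the catalogue reagent 2-chloro-N-methoxy-N-methylacetamide, which has no acidic N–H, to give 2-chloro-1-[4-iodo-2-(1-{[2-(trimethylsilyl)ethoxy]methyl}-1H-pyrrol-2-yl)-1,3-oxazol-5-yl]ethan-1-one F3. SN2 displacement of chloride with excess 4-methylbenzenesulfonamide and K2CO3 in MeCN rejoins the route at 16.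

**Step 2.** In hot, acidic aqueous copper bromide the silyl group ortho to methoxy may be lost by protodesilylation or bromodesilylation, and the triflate may be hydrolysed.
Fallback: bromine would be introduced through nitrogen under non-aqueous conditions. It sets out from 2. Copper-catalysed oxidative amination of the boronate with aqueous ammonia (Chan–Lam type, Cu2O cat., MeOH, air, rt) would give 5-amino-3-methoxy-2-(trimethylsilyl)phenyl trifluoromethanesulfonate F4. Sandmeyer bromination (tert-butyl nitrite, CuBr2, MeCN, 0 °C to rt) rejoins the route at 3.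

**Step 9.** Cleavage of the alkoxymethyl group may stall at the N-hydroxymethyl stage. Prolonged heating with basic fluoride may cause loss of iodine from the electron-rich product.
Fallback: a Lewis acid and then hydroxide would replace fluoride. It sets out from 19. BF3·OEt2 in CH2Cl2 at 0 °C should cleave the silylethyl ether to give [2-(5-{6-bromo-4-methoxy-1-(4-methylbenzenesulfonyl)-1H-indol-3-yl}-4-iodo-1,3-oxazol-2-yl)-1H-pyrrol-1-yl]methanol F5. KOH in MeOH/THF/H2O at 40 °C should then expel formaldehyde and cleave the indole sulfonamide, arriving at 20.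

## Further compounds

F1 | step 8 | methyl N-(4-methylbenzenesulfonyl)glycinate | COC(=O)CNS(=O)(=O)c1ccc(C)cc1
F2 | step 8 | 6-bromo-4-methoxy-1-(4-methylbenzenesulfonyl)indolin-3-one | COc1cc(Br)cc2c1C(=O)CN2S(=O)(=O)c1ccc(C)cc1
F3 | step 7 | 2-chloro-1-[4-iodo-2-(1-{[2-(trimethylsilyl)ethoxy]methyl}-1H-pyrrol-2-yl)-1,3-oxazol-5-yl]ethan-1-one | ClCC(=O)c1oc(nc1I)-c1cccn1COCC[Si](C)(C)C
F4 | step 2 | 5-amino-3-methoxy-2-(trimethylsilyl)phenyl trifluoromethanesulfonate | COc1cc(N)cc(OS(=O)(=O)C(F)(F)F)c1[Si](C)(C)C
F5 | step 9 | [2-(5-{6-bromo-4-methoxy-1-(4-methylbenzenesulfonyl)-1H-indol-3-yl}-4-iodo-1,3-oxazol-2-yl)-1H-pyrrol-1-yl]methanol | COc1cc(Br)cc2c1c(cn2S(=O)(=O)c1ccc(C)cc1)-c1oc(nc1I)-c1cccn1CO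
A1 | alternative 1 | 6-bromo-3-iodo-4-methoxy-1-(4-methylbenzenesulfonyl)-1H-indole | COc1cc(Br)cc2c1c(I)cn2S(=O)(=O)c1ccc(C)cc1
A2 | alternative 1 | 5-(4,4,5,5-tetramethyl-1,3,2-dioxaborolan-2-yl)-2-(triisopropylsilyl)-1,3-oxazole | CC(C)[Si](C(C)C)(C(C)C)c1ncc(o1)B1OC(C)(C)C(C)(C)O1
A3 | alternative 1 | 6-bromo-4-methoxy-1-(4-methylbenzenesulfonyl)-3-[2-(triisopropylsilyl)-1,3-oxazol-5-yl]-1H-indole | COc1cc(Br)cc2c1c(cn2S(=O)(=O)c1ccc(C)cc1)-c1cnc(o1)[Si](C(C)C)(C(C)C)C(C)C
A4 | alternative 2 | N-[2-(6-bromo-4-methoxy-1H-indol-3-yl)-2-oxoethyl]-1H-pyrrole-2-carboxamide | COc1cc(Br)cc2[nH]cc(C(=O)CNC(=O)c3ccc[nH]3)c12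
A5 | alternative 2 | 6-bromo-4-methoxy-3-[2-(1H-pyrrol-2-yl)-1,3-oxazol-5-yl]-1H-indole | COc1cc(Br)cc2[nH]cc(-c3cnc(-c4ccc[nH]4)o3)c12
A6 | alternative 3 | 2-[(3-bromo-5-methoxyphenyl)amino]-1-[4-iodo-2-(1-{[2-(trimethylsilyl)ethoxy]methyl}-1H-pyrrol-2-yl)-1,3-oxazol-5-yl]ethan-1-one | COc1cc(Br)cc(NCC(=O)c2oc(nc2I)-c2cccn2COCC[Si](C)(C)C)c1
A7 | alternative 3 | 4-bromo-3-[4-iodo-2-(1-{[2-(trimethylsilyl)ethoxy]methyl}-1H-pyrrol-2-yl)-1,3-oxazol-5-yl]-6-methoxy-1H-indole | COc1cc(Br)c2c(c1)[nH]cc2-c1oc(nc1I)-c1cccn1COCC[Si](C)(C)C
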